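A one-step picture has the loss of substrate thinning as the charges thin, so we read the winter and noon runs against it, and the reading to watch is how fast that loss fades.

| flask | substrate | coupling partner | remark | time |
|---|---|---|---|---|
| winter | 1 M | 1 M | run made earlier |  |
| noon | 1 M | 1.1 M | run made earlier |  |
| teal | 1.0 M | 0.950 M |  | 80 min |
| grey | 1.0 M | 1.40 M |  | 80 min |

| run | time / min | target / % | intermediate / % | side product / % | substrate / % |
|---|---|---|---|---|---|
| winter | 8.00 | 2.1 | 9.2 | 1.3 | 88.4 |
| winter | 15.0 | 4.6 | 10.6 | 1.7 | 81.9 |
| winter | 25.0 | 8.7 | 10.5 | 4.7 | 76.6 |
| winter | 30.0 | 12.0 | 8.9 | 4.7 | 73.9 |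
| winter | 40.0 | 15.3 | 7.5 | 6.6 | 70.8 |
| noon | 8.00 | 1.2 | 8.5 | 1.8 | 87.6 |
| noon | 15.0 | 3.7 | 11.5 | 2.6 | 81.1 |
| noon | 25.0 | 8.9 | 11.1 | 3.9 | 73.5 |
| noon | 30.0 | 12.1 | 10.4 | 5.7 | 71.4 |
| noon | 40.0 | 16.0 | 7.8 | 8.2 | 67.9 |

(standard deviation of a reading: 0.5 percentage points)

- percent here means substrate units held: one side product counts as two
- the earlier runs were read with a standard deviation of 0.5 percentage points
- a reading or a percentage of target counts all its forms, free or not

* which of these there is most of at the end, counted by the substrate in it, teal (target / side product / intermediate / substrate)
* which of these there is most of at the end, counted by the substrate in it, grey (target / side product / intermediate / substrate)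
* amount of the one of these that there is most of at the end, in percent of the substrate charged, teal
* amount of the one of these that there is most of at the end, in percent of the substrate charged, grey

The first rung is the intermediate: in the winter run it stands at 9.2 % by 8.00 min, and it later sinks to 7.5 % at 40.0 min while target climbs to 15.3 %. The next rung is the fading itself. The winter run loses 18.1 % of its substrate in the first 15.0 min but 8 percentage points in the next equal interval. Read as an exponential fade, this gives a fade time of 18.4 min. The last rung is the asked 80 min, which is 4.35 fade times, so a fraction 0.0129 of the fading loss is still to come and the end state is what we must estimate: the stall.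

Summing the fading intervals gives the substrate lost at the stall. Divided by the coupling partner charged, this reads 0.324 for winter and 0.353 for noon. Their mean is 0.339, and we carry this reading as the reach: substrate lost at the stall per coupling partner charged. Our own reckoning leaves 67.8 % substrate in teal and 52.6 % in grey. In grey the reckoned lost part, 47.4 %, is less than the reckoned substrate left, so on this reckoning substrate stays ahead of any product even if one product took the whole loss.

The forecast names substrate for teal and substrate for grey, with 64 % and 53 %, and holds that “target probably binds and inhibits something”. Our teal figure stands 3.8 points above it.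

Teal ends with most substrate, 66.9 %, and grey ends with most substrate, 55.4 %.

    substrate + intermediate → side product (k = 0.0124 L mol⁻¹ min⁻¹)
    intermediate → target (k = 0.0417 min⁻¹)
    coupling partner → decomposed reagent (k = 0.0251 min⁻¹)
    substrate + coupling partner ⇌ intermediate (K = 1.20 L mol⁻¹, k = 0.0182 L mol⁻¹ min⁻¹)
    crystals ⇌ target, rate k5*(cs5 - [target]) while solid is left; crystals form when [target] > cs5 (solubility = 27.0 mM, k = 1.21 min⁻¹)

At 80.0 min grey holds 0.916 M of decomposed reagent from 1.40 M of coupling partner charged, with 7.0 % of that charge still free. At 800 min grey holds 53.0 % of substrate, so the reach read back there is 0.336. Put to the neighbour of grey with 2.4 M of coupling partner, the carried reach of 0.339 leaves 18.7 % of substrate, and that flask holds 36.8 % at its end.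

(The data stem from a simulated flask with made-up constants, and the scatter is random.)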